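## Structural features

The target is the depsidone salazinic acid as its (S)-lactol. Two benzene rings are joined by an aryl ester (C-11(=O)–O-10) and a diaryl ether (O-5), which together close a seven-membered 1,4-dioxepin-11-one; dibenzo[b,e][1,4]dioxepin-11-one numbering is used throughout. Ring A carries CH3 at C-1, the only aromatic hydrogen at C-2, OH at C-3 and CHO at C-4, so the formyl group is wedged between the phenol and the ether oxygen. Ring B is fully substituted. It bears O-5 at C-5a, the lactol carbon on C-6, the lactone carbonyl on C-7, OH at C-8, CH2OH at C-9 and O-10 at C-9a, and C-6 and C-7 are bridged by a five-membered 3-hydroxyphthalide ring. The lactol carbon is the only stereocentre, so no neighbouring centre can relay configuration to it. Because it is the cyclic form of an ortho-formyl benzoic acid, it can racemise by ring opening. The fragile groups are the activated aryl ester (alcoholysis), the free aldehyde, the ortho-hydroxybenzyl alcohol (quinone methide formation, hydrogenolysis) and the lactol itself. The real difficulties are the regiocontrolled hexasubstitution of ring B, a diaryl ether with four ortho substituents, and creating and then keeping a configurationally labile centre. The key step exploits the ortho relation on ring B between the carbonyl carbon on C-7 and the lactol carbon on C-6. A halide at C-7 and an aldehyde at C-6 allow the five-membered ring and its stereocentre to be made in one carbonylation.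

## Logic of the disconnections

**26 ⇒ 25.** The four O–CH2Ph bonds are cut, at the oxygens on C-3 and C-8, at the CH2O group on C-9 and at the lactol oxygen. A free lactol can racemise through the open formyl acid, whereas its O-alkyl acetal cannot, so the stereocentre travels as an acetal until the last step. Cleavage must occur on the benzyl side and must deliver the neutral lactol rather than its anion, which would open at once. This points to hydrogenolysis. The gain is one protecting-group type and one final step. The demand is a neutral, aprotic reduction that is stopped in time, so that it spares the C-4 formyl group, the aryl–CH2–O bond at C-9 and the benzylic C–O bonds of the lactol ring.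

**25 ⇒ 22 + 23 + 15.** Three bonds are cut: C-7–C(=O), C(=O)–O and acetal C–O(benzyl). This removes a ring, a carbon atom and the stereocentre together and leaves an achiral bromo dialdehyde. The halide must stand at C-7 and the aldehyde at C-6, and this mapping onto 26 was checked atom by atom; both 25 and 26 are (S). The C-4 aldehyde of 22 is left free, because unmasking it after the stereocentre is set would need acid. The forward step must select one hemiacetal configuration, must not open the C-11 aryl ester and must not divert the acyl-metal species to an open ester.

**22 ⇒ 21 ⇒ 19.** The O–benzyl bond at C-8 is cut, then the ester bond C-11–O-10. Only the oxygen on C-9a can reach the acid geometrically, so the free C-8 phenol of 19 needs no protection during ring closure and is capped afterwards. The gain is an open diaryl ether. The demand is activation of a benzoic acid with two ortho substituents, under dilution.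

**19 ⇒ 18 ⇒ 9 + 17.** Two acetal-type phenol protecting groups and one tert-butyl ester are removed together by acid. Then the C-4a–O-5 bond is cut. This bond is made first and intermolecularly, with only one free phenol in 9. If the rings were joined through the ester first, a neighbouring phenoxide could take over the acyl group and scramble the regiochemistry of the two catechol oxygens. The gain is two rings of similar size. The demand is an aryl fluoride activated from both ortho positions, so that a hindered, stabilised phenoxide can attack it.

**9 ⇒ 8 ⇒ 5.** The C-6–CHO bond is cut, then the C-5a–O bond. The intermediate 5 is mirror-symmetric. Its two bromides are equivalent, so turning one into OH places the oxygen at C-5a and leaves the other bromide at C-7 with no regiochemical choice. The only remaining ring C–H is then ortho to the new phenol. Para-hydroxylation of a catechol was rejected because it is inefficient and leaves the two catechol oxygens undifferentiated.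

**5 ⇒ 4 ⇒ 2 ⇒ 1.** The two C–Br bonds, the aryl–CH2 bond at C-9 and the two phenol protecting groups are cut. The CH2O carbon is introduced already oxidised and already benzylated, by metalation between the two directing oxygens. Oxidation of an aryl methyl group was rejected, because radical bromination does not tolerate benzyl ethers, aldehydes or so electron-rich a ring. The demand is that no aryl benzyl ether is present during the deprotonation with alkyllithium.

**17 ⇒ 16 ⇒ 14 + 15.** The O–tert-butyl bond and the aryl–CO2H bond are cut. The carboxyl carbon comes from a palladium carbonylation, which tolerates the aldehyde. The ester is closed by O-alkylation, which avoids attack at a hindered carbonyl group.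

**14 ⇒ 12 ⇒ 11 ⇒ 10.** The aryl–CHO bond, the O–benzyl bond and the C–Br bond are cut. The formyl group must precede the ester, because an ortho-methyl benzoate would be deprotonated at its methyl group. The C–H between fluorine and oxygen is the most acidic ring position, and the phenol directs bromine to its para position.

## Other disconnections considered

**Alternative 1:** Ring B itself is cut at C-6–C-7 and C-8–C-9, together with the O-10–C-9a bond. In the forward sense the triyne A1 would be heated in a hexadehydro-Diels–Alder reaction. In A1 a 1,3-diyne and a silyl propiolate are tied together through the future acetal carbon and lactone ester. The benzyne between C-9a and C-5a would be trapped by the ring-A acid A2 to give the depside A3.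
- **In its favour:** ring B and the lactone ring arise in one metal-free step from an open chain, which is better than the stepwise substitution of the chosen plan. The stereocentre rests on a separable auxiliary acetal rather than on an untested catalytic induction, which is also a better position. No carbon monoxide is needed.
- **Against it, on structure:** A1 is an acyloxy-alkoxy acetal on a propargylic carbon. It ionises easily and would have to survive heating in the presence of a carboxylic acid, which can epimerise it.
- **Against it, on mechanism:** the trap is intermolecular, it must place oxygen at C-9a and not at C-5a, and A2 also offers a phenol.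
- **What remains after the key step:** A3 has hydrogen at C-5a and silicon at C-8. Oxidation of the C–Si bond and an oxidative C–H aryloxylation to close the seven-membered ring must therefore follow, and the latter has little support on such a crowded, electron-poor ring.
- **On step economy:** one uncertain step of the chosen plan is exchanged for at least two, and several steps follow the key step instead of one. The final hydrogenolysis and the lability of the lactol are the same in both plans.

**Alternative 2:** Ring B is cut at C-7–C-8 and C-5a–C-6. The diene A4 is a bis(silyloxy) methoxy diene that bears ring A as an aryloxy group on its terminus. It would add to the bromobutenolide A5, and loss of hydrogen bromide and methanol would aromatise the adduct to the diaryl ether A6.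
- **In its favour:** the stereocentre comes from a 5-alkoxybutenolide that can be purified as one diastereomer by known means, so on stereocontrol this plan is the safer one. The polarity matches, since the nucleophilic aryloxy-bearing terminus meets the β-carbon of A5. The crowded O-5 link is made earlier as an alkylation at sp3 carbon, which is easier than the substitution at an aromatic carbon used in the chosen plan.
- **Against it, on structure:** A4 is a tetrasubstituted, hydrolytically sensitive ketene acetal diene with an inner CH2O substituent and a very bulky terminus, so the s-cis form and the approach to A5 are both strained.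
- **Against it, on mechanism:** aromatisation and desilylation need acid or base next to the acetal centre.
- **On step economy:** after A6 there remain deallylation, lactonisation, acidic release of the ring-A aldehyde (a threat to the acetal) and hydrogenolysis, against one step after the key step in the chosen plan. A4 needs a ring A as elaborate as 17 plus a chain, so the total should not be lower. Both plans share the last hydrogenolysis and the lability of the lactol.

**Alternative 3:** Three ring-A bonds are cut: C-11a–C-4a, C-4–C-3 and C-2–C-1. A rhodium or ruthenium catalyst would join the tethered butynoate and aryl ynol ether of the diyne A7 with benzyl ethynyl ether A8 in a [2+2+2] cycloaddition, giving the depsidone A9 with ring A and the dioxepinone formed together.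
- **In its favour:** no aromatic ring-A building block is needed. Both links to ring B are made as simple O-functionalisations before the rings exist, which avoids the hindered aromatic substitution and the lactonisation. On these two points it is better than the chosen plan, and its convergence is at least equal.
- **Against it, on structure:** A7 must already hold the complete ring B with the phthalide acetal, so the central problem of the stereocentre is moved rather than solved. The strongly basic preparation of an aryl ynol ether also does not suit a lactone acetal.
- **Against it, on mechanism:** the two alkynes are held by a five-atom tether, and a metallacycle that leads to a seven-membered ring forms reluctantly. A8 must insert with one orientation, is thermally labile and can oligomerise.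
- **On step economy:** desilylation, oxidation to the aldehyde and hydrogenolysis follow A9, three steps against one. The last step is common to both plans.

Key step: step 15

Assumption: the sense of induction of a chiral diphosphine in step 15 cannot be predicted, so the ligand antipode that leads to the (S)-acetal is taken as the one used; the free lactol 26 is taken to hold its configuration only in neutral aprotic media at or below room temperature, because ring–chain tautomerism to the formyl acid would racemise it.

## Route

Step 1
Reactants: 1 resorcinol
Product: 2 1,3-bis(methoxymethoxy)benzene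
Conditions: NaH (2.3 equiv), MOMCl (2.3 equiv), DMF, 0 °C → rt
Reagents that add atoms: chloromethyl methyl ether, COCCl
Why: Williamson O-alkylation of both phenoxides; the MOM groups are strong directors for metalation, tolerate base and organolithiums, and leave later under the same acid treatment as the tert-butyl ester.

Step 2
Reactants: 2 1,3-bis(methoxymethoxy)benzene
Product: 4 2-[(benzyloxy)methyl]-1,3-bis(methoxymethoxy)benzene, via 2-lithio arene 3 (not isolated)
Conditions: n-BuLi, THF, 0 °C; BnOCH2Cl, −78 °C → rt
Reagents that add atoms: benzyl chloromethyl ether, ClCOCc1ccccc1; n-butyllithium, [Li]CCCC (lithium stays only in 3)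
Why: Directed ortho-metalation takes the C–H between the two MOM ethers, and alkylation of the aryllithium with an α-chloro ether delivers the CH2OBn group in one operation. No benzyl ether is present while the base acts.

Step 3
Reactants: 4 2-[(benzyloxy)methyl]-1,3-bis(methoxymethoxy)benzene
Product: 5 3-[(benzyloxy)methyl]-1,5-dibromo-2,4-bis(methoxymethoxy)benzene
Conditions: NBS (2.1 equiv), MeCN, 0 °C → rt, dark
Reagents that add atoms: N-bromosuccinimide, O=C1CCC(=O)N1Br
Why: Electrophilic aromatic bromination; the two equivalent positions ortho to one and para to the other MOM ether are the only activated ones, so exhaustive dibromination has no regiochemical choice and keeps the mirror symmetry. Ionic conditions in the dark spare the benzylic C–H bonds.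

Step 4
Reactants: 5 3-[(benzyloxy)methyl]-1,5-dibromo-2,4-bis(methoxymethoxy)benzene
Product: 8 3-[(benzyloxy)methyl]-5-bromo-2,4-bis(methoxymethoxy)phenol, via monolithio arene 6 (not isolated), via dimethyl arylboronate 7 (not isolated)
Conditions: n-BuLi (1.0 equiv), THF, −78 °C; B(OMe)3, −78 → 0 °C; 30% H2O2, AcOH, 0 °C → rt
Reagents that add atoms: hydrogen peroxide, OO; trimethyl borate, COB(OC)OC (kept only in 7); n-butyllithium, [Li]CCCC (lithium stays only in 6)
Why: Bromine–lithium exchange, borylation and oxidation convert one aryl bromide into a phenol; the bromides are equivalent by symmetry, so one equivalent of n-BuLi desymmetrises 5 without a regiochemical issue, and exchange at −78 °C is far faster than deprotonation of the benzylic ether. The new OH becomes O-5 and the surviving bromide sits at the future C-7.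

Step 5
Reactants: 8 3-[(benzyloxy)methyl]-5-bromo-2,4-bis(methoxymethoxy)phenol
Product: 9 4-[(benzyloxy)methyl]-2-bromo-6-hydroxy-3,5-bis(methoxymethoxy)benzaldehyde
Conditions: MgCl2, Et3N, (CH2O)n, MeCN, reflux; dilute HCl work-up
Reagents that add atoms: paraformaldehyde (as formaldehyde), C=O
Why: Casnati–Skattebøl ortho-formylation; the magnesium phenoxide delivers formaldehyde only to the ortho carbon, here the single ring C–H left, and a second formaldehyde accepts hydride to raise the carbon to the aldehyde level.

Step 6
Reactants: 10 3-fluoro-5-methylphenol
Product: 11 4-bromo-3-fluoro-5-methylphenol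
Conditions: NBS (1.0 equiv), MeCN, −10 → 0 °C
Reagents that add atoms: N-bromosuccinimide, O=C1CCC(=O)N1Br
Why: Electrophilic aromatic bromination of a phenol in a polar solvent goes para to OH, as with 3-substituted and 3,5-disubstituted phenols in general; this marks the carbon that will carry the carboxyl group.

Step 7
Reactants: 11 4-bromo-3-fluoro-5-methylphenol
Product: 12 5-(benzyloxy)-2-bromo-1-fluoro-3-methylbenzene
Conditions: BnBr, K2CO3, DMF, rt
Reagents that add atoms: benzyl bromide, BrCc1ccccc1
Why: Williamson ether synthesis; the benzyl ether helps to acidify the neighbouring C–H and is removed in the final hydrogenolysis.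

Step 8
Reactants: 12 5-(benzyloxy)-2-bromo-1-fluoro-3-methylbenzene
Product: 14 6-(benzyloxy)-3-bromo-2-fluoro-4-methylbenzaldehyde, via aryllithium 13 (not isolated)
Conditions: LDA, THF, −78 °C; DMF, −78 °C; 1 M HCl
Reagents that add atoms: N,N-dimethylformamide, CN(C)C=O; lithium diisopropylamide, [Li]N(C(C)C)C(C)C (lithium stays only in 13)
Why: Directed ortho-metalation with a lithium amide removes the C–H between fluorine and benzyloxy, the most acidic ring position, without touching the bromide; at −78 °C the ortho-fluoro aryllithium does not lose LiF. The formyl group is set before the ester because an ortho-methyl benzoate would be deprotonated at its methyl group.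

Step 9
Reactants: 14 6-(benzyloxy)-3-bromo-2-fluoro-4-methylbenzaldehyde; 15 carbon monoxide
Product: 16 4-(benzyloxy)-2-fluoro-3-formyl-6-methylbenzoic acid
Conditions: Pd(OAc)2 (3 mol %), Xantphos (4 mol %), Et3N, H2O (10 equiv), 1,4-dioxane, CO (3 bar), 85 °C
Reagents that add atoms: water, O
Why: Palladium-catalysed hydroxycarbonylation of an aryl bromide tolerates the aldehyde that rules out organometallic carboxylation. A tertiary amine and little water keep hydroxide low, so the activated fluoride should persist.

Step 10
Reactants: 16 4-(benzyloxy)-2-fluoro-3-formyl-6-methylbenzoic acid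
Product: 17 tert-butyl 4-(benzyloxy)-2-fluoro-3-formyl-6-methylbenzoate
Conditions: Cl3CC(=NH)OtBu, BF3·OEt2 (cat.), CH2Cl2–cyclohexane, rt
Reagents that add atoms: tert-butyl 2,2,2-trichloroacetimidate, CC(C)(C)OC(=N)C(Cl)(Cl)Cl
Why: Esterification by O-alkylation with a tert-butyl cation equivalent avoids nucleophilic attack at a carbonyl group flanked by two ortho substituents. The ester resists the carbonate base of step 11 and leaves with acid.

Step 11
Reactants: 9 4-[(benzyloxy)methyl]-2-bromo-6-hydroxy-3,5-bis(methoxymethoxy)benzaldehyde; 17 tert-butyl 4-(benzyloxy)-2-fluoro-3-formyl-6-methylbenzoate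
Product: 18 tert-butyl 4-(benzyloxy)-2-{3-[(benzyloxy)methyl]-5-bromo-6-formyl-2,4-bis(methoxymethoxy)phenoxy}-3-formyl-6-methylbenzoate
Conditions: K2CO3, DMF, 50 °C
Reagents that add atoms: none
Why: Nucleophilic aromatic substitution by addition–elimination; the fluoride lies between a formyl and an ester group, which stabilise the anionic adduct, and the nucleophile approaches perpendicular to the ring so the ortho groups hinder it little. The phenol of 9 is the only free OH, so O-5 is placed without ambiguity.

Step 12
Reactants: 18 the diaryl ether of step 11
Product: 19 4-(benzyloxy)-2-{3-[(benzyloxy)methyl]-5-bromo-6-formyl-2,4-dihydroxyphenoxy}-3-formyl-6-methylbenzoic acid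
Conditions: TFA–CH2Cl2 (1:3), H2O (5 equiv), 0 °C → rt
Reagents that add atoms: none
Why: Acidolysis removes both aryl MOM ethers and the tert-butyl ester in one operation, while aryl and alkyl benzyl ethers persist. The formyl group para to the CH2OBn carbon disfavours ionisation of that benzylic ether.

Step 13
Reactants: 19 the hydroxy acid of step 12
Product: 21 3-(benzyloxy)-9-[(benzyloxy)methyl]-7-bromo-8-hydroxy-1-methyl-11-oxo-11H-dibenzo[b,e][1,4]dioxepine-4,6-dicarbaldehyde, via mixed trifluoroacetic anhydride 20 (not isolated)
Conditions: (CF3CO)2O (2 equiv), toluene (0.005 M), 0 °C → rt; aq. NaHCO3 wash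
Reagents that add atoms: trifluoroacetic anhydride, O=C(OC(=O)C(F)(F)F)C(F)(F)F (kept only in 20)
Why: Lactonisation through a mixed anhydride, the classical depsidone closure; a benzoic acid with two ortho substituents reacts through an acylium-like species, so hindrance at the carbonyl matters little. Only the OH on C-9a can reach the acyl carbon (seven-membered ring), and any trifluoroacetate on the C-8 phenol falls off in the wash.

Step 14
Reactants: 21 the depsidone phenol of step 13
Product: 22 3,8-bis(benzyloxy)-9-[(benzyloxy)methyl]-7-bromo-1-methyl-11-oxo-11H-dibenzo[b,e][1,4]dioxepine-4,6-dicarbaldehyde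
Conditions: BnBr, K2CO3, acetone, 45 °C
Reagents that add atoms: benzyl bromide, BrCc1ccccc1
Why: Williamson O-alkylation of the C-8 phenol under carbonate in acetone, conditions commonly used for O-alkylation of depsidones without opening the aryl ester.

Step 15
Reactants: 22 the bromo formyl depsidone of step 14; 23 benzyl alcohol (3 equiv); 15 carbon monoxide
Product: 25 (1S)-1,4,10-tris(benzyloxy)-5-[(benzyloxy)methyl]-8-methyl-3,7-dioxo-1,3-dihydro-7H-isobenzofuro[4,5-b][1,4]benzodioxepine-11-carbaldehyde (22 with C-7–Br and C-6–CHO replaced by the fused ring C-7–C(=O)–O–CH(OBn)–C-6, S at the acetal carbon), via bromo hemiacetal 24 (not isolated)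
Conditions: Pd(OAc)2 (5 mol %), chiral Josiphos-type diphosphine (6 mol %), iPr2NEt (2 equiv), CO (3 bar), toluene, 4 Å MS, 65 °C
Reagents that add atoms: none
Why: Proposed new method: Pd(0) carrying the chiral diphosphine should add oxidatively to the C-7–Br bond of 22, which the ortho formyl group activates, and 15 should insert to give an aroyl-palladium(II) bromide lying next to the C-6 aldehyde. 23 adds reversibly to that aldehyde (24 and its acyl-palladium counterpart), the amine takes up HBr, the hemiacetal oxygen binds to palladium, and C(acyl)–O bond formation from the six-membered palladacycle releases 25 and Pd(0). The closest known reaction type is the palladium-catalysed carbonylative cyclisation of 2-halobenzaldehydes with primary alcohols to racemic 3-alkoxyphthalides; what is new is asking a chiral ligand to choose between the hemiacetal antipodes. The one ring closed is the γ-lactone, formally by 5-exo-trig attack of the hemiacetal oxygen on the acyl carbon. The one new stereocentre is set by the ligand in a dynamic kinetic resolution: the two hemiacetal configurations interconvert quickly through the aldehyde, so under Curtin–Hammett conditions the diastereomeric palladacycle that closes faster decides the configuration, and the (S)-acetal cannot reopen in the weakly basic aprotic medium. Site selectivity is secured by the substrate, since only C-7 bears a halide and only the C-6 aldehyde therefore has an acyl-metal neighbour; the C-4 aldehyde can only form a hemiacetal that falls apart on work-up. Chemoselectivity against direct alcoholysis to an open benzyl ester and against acyl transfer away from the metal is sought through the intramolecular capture, a small excess of 23, a hindered non-nucleophilic amine and the absence of carboxylate or pyridine-type additives. The same choices, together with molecular sieves, protect the C-11 aryl ester, which is also shielded by the C-1 methyl group.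

Step 16
Reactants: 25 the (S)-benzyl acetal of step 15
Product: 26 (1S)-1,4,10-trihydroxy-5-(hydroxymethyl)-8-methyl-3,7-dioxo-1,3-dihydro-7H-isobenzofuro[4,5-b][1,4]benzodioxepine-11-carbaldehyde, (S)-salazinic acid
Conditions: H2 (1 atm), 10% Pd/C, THF–EtOAc, 0 → 15 °C, stopped after uptake of 4 equiv; cold filtration and concentration
Reagents that add atoms: none
Why: Catalytic hydrogenolysis cleaves the four unhindered PhCH2–O bonds, as in the release of lactols from benzyl glycosides; the C–O bond at the stereocentre is not touched, so the configuration is retained and the lactol appears in neutral form. The crowded ring B should adsorb poorly, which protects its own benzylic C–O bonds, and the aldehyde with two ortho substituents, hydrogen-bonded once the phenol is free, should be reduced slowly.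

## Compound list

1 | resorcinol | Oc1cccc(O)c1 | starting material
2 | 1,3-bis(methoxymethoxy)benzene | COCOc1cccc(OCOC)c1 | intermediate
3 | 2,6-bis(methoxymethoxy)phenyllithium (not isolated) | [Li]c1c(OCOC)cccc1OCOC | intermediate
4 | 2-[(benzyloxy)methyl]-1,3-bis(methoxymethoxy)benzene | COCOc1cccc(OCOC)c1COCc1ccccc1 | intermediate
5 | 3-[(benzyloxy)methyl]-1,5-dibromo-2,4-bis(methoxymethoxy)benzene | COCOc1c(Br)cc(Br)c(OCOC)c1COCc1ccccc1 | intermediate
6 | 3-[(benzyloxy)methyl]-5-bromo-2,4-bis(methoxymethoxy)phenyllithium (not isolated) | [Li]c1cc(Br)c(OCOC)c(COCc2ccccc2)c1OCOC | intermediate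
7 | dimethyl {3-[(benzyloxy)methyl]-5-bromo-2,4-bis(methoxymethoxy)phenyl}boronate (not isolated) | COB(OC)c1cc(Br)c(OCOC)c(COCc2ccccc2)c1OCOC | intermediate
8 | 3-[(benzyloxy)methyl]-5-bromo-2,4-bis(methoxymethoxy)phenol | Oc1cc(Br)c(OCOC)c(COCc2ccccc2)c1OCOC | intermediate
9 | 4-[(benzyloxy)methyl]-2-bromo-6-hydroxy-3,5-bis(methoxymethoxy)benzaldehyde | O=Cc1c(O)c(OCOC)c(COCc2ccccc2)c(OCOC)c1Br | intermediate
10 | 3-fluoro-5-methylphenol | Cc1cc(O)cc(F)c1 | starting material
11 | 4-bromo-3-fluoro-5-methylphenol | Cc1cc(O)cc(F)c1Br | intermediate
12 | 5-(benzyloxy)-2-bromo-1-fluoro-3-methylbenzene | Cc1cc(OCc2ccccc2)cc(F)c1Br | intermediate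
13 | 6-(benzyloxy)-3-bromo-2-fluoro-4-methylphenyllithium (not isolated) | Cc1cc(OCc2ccccc2)c([Li])c(F)c1Br | intermediate
14 | 6-(benzyloxy)-3-bromo-2-fluoro-4-methylbenzaldehyde | Cc1cc(OCc2ccccc2)c(C=O)c(F)c1Br | intermediate
15 | carbon monoxide | [C-]#[O+] | starting material
16 | 4-(benzyloxy)-2-fluoro-3-formyl-6-methylbenzoic acid | Cc1cc(OCc2ccccc2)c(C=O)c(F)c1C(=O)O | intermediate
17 | tert-butyl 4-(benzyloxy)-2-fluoro-3-formyl-6-methylbenzoate | Cc1cc(OCc2ccccc2)c(C=O)c(F)c1C(=O)OC(C)(C)C | intermediate
18 | tert-butyl 4-(benzyloxy)-2-{3-[(benzyloxy)methyl]-5-bromo-6-formyl-2,4-bis(methoxymethoxy)phenoxy}-3-formyl-6-methylbenzoate | Cc1cc(OCc2ccccc2)c(C=O)c(Oc2c(C=O)c(Br)c(OCOC)c(COCc3ccccc3)c2OCOC)c1C(=O)OC(C)(C)C | intermediate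
19 | 4-(benzyloxy)-2-{3-[(benzyloxy)methyl]-5-bromo-6-formyl-2,4-dihydroxyphenoxy}-3-formyl-6-methylbenzoic acid | Cc1cc(OCc2ccccc2)c(C=O)c(Oc2c(C=O)c(Br)c(O)c(COCc3ccccc3)c2O)c1C(=O)O | intermediate
20 | mixed anhydride of 19 with trifluoroacetic acid (not isolated) | Cc1cc(OCc2ccccc2)c(C=O)c(Oc2c(C=O)c(Br)c(O)c(COCc3ccccc3)c2O)c1C(=O)OC(=O)C(F)(F)F | intermediate
21 | 3-(benzyloxy)-9-[(benzyloxy)methyl]-7-bromo-8-hydroxy-1-methyl-11-oxo-11H-dibenzo[b,e][1,4]dioxepine-4,6-dicarbaldehyde | Cc1cc(OCc4ccccc4)c(C=O)c2c1C(=O)Oc1c(COCc4ccccc4)c(O)c(Br)c(C=O)c1O2 | intermediate
22 | 3,8-bis(benzyloxy)-9-[(benzyloxy)methyl]-7-bromo-1-methyl-11-oxo-11H-dibenzo[b,e][1,4]dioxepine-4,6-dicarbaldehyde | Cc1cc(OCc4ccccc4)c(C=O)c2c1C(=O)Oc1c(COCc4ccccc4)c(OCc4ccccc4)c(Br)c(C=O)c1O2 | intermediate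
23 | benzyl alcohol | OCc1ccccc1 | starting material
24 | benzyl hemiacetal of 22 at the C-6 aldehyde, both configurations interconverting (not isolated) | Cc1cc(OCc4ccccc4)c(C=O)c2c1C(=O)Oc1c(COCc4ccccc4)c(OCc4ccccc4)c(Br)c(C(O)OCc4ccccc4)c1O2 | intermediate
25 | (1S)-1,4,10-tris(benzyloxy)-5-[(benzyloxy)methyl]-8-methyl-3,7-dioxo-1,3-dihydro-7H-isobenzofuro[4,5-b][1,4]benzodioxepine-11-carbaldehyde | Cc1cc(OCc4ccccc4)c(C=O)c2c1C(=O)Oc1c(COCc4ccccc4)c(OCc4ccccc4)c3c(c1O2)[C@@H](OCc1ccccc1)OC3=O | intermediate
26 | (1S)-1,4,10-trihydroxy-5-(hydroxymethyl)-8-methyl-3,7-dioxo-1,3-dihydro-7H-isobenzofuro[4,5-b][1,4]benzodioxepine-11-carbaldehyde | Cc1cc(O)c(C=O)c2c1C(=O)Oc1c(CO)c(O)c3c(c1O2)[C@@H](O)OC3=O | target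

## Step count and least certain steps

Total step count: 16. Longest linear sequence: 11 steps (steps 1–5 followed by 11–16; the ring-A branch, steps 6–10 followed by 11–16, is equally long).

**Step 15 (key step, new in its asymmetric form).**
- **Main risk:** poor enantioselection, because ring closure can escape the chiral metal. The aldehyde oxygen may attack the acyl-palladium first, giving a planar cyclic oxocarbenium ion that picks up 23 without ligand control. Alternatively, direct alcoholysis to an open ester followed by base-induced isomerisation gives racemic material.
- **Second risk:** slow oxidative addition at a bromide with two ortho substituents. This would force higher temperatures, at which alcoholysis of the C-11 aryl ester sets in.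
- **Fallback (known chemistry):** starting from 22, the established racemic carbonylative cyclisation is run with an achiral catalyst (PdCl2(PPh3)2 or Pd(OAc)2/dppf, iPr2NEt, 23, 15, toluene). It should give 25 together with its mirror image, the (R)-benzyl acetal F1. The two are separated by preparative chromatography on a chiral stationary phase. F1 is returned to the racemate with catalytic TsOH in the presence of 23 (acetal exchange through the oxocarbenium ion) and passed through again. The fallback rejoins the route at 25.

**Step 16.**
- **Main risk:** over-reduction. The alkyl benzyl ether at C-9 is the slowest of the four to cleave, and the longer exposure it needs invites hydrogenolysis on the ring-B side of that ether, reduction of the C-4 aldehyde and cleavage of the benzylic C–O bonds of the lactol ring.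
- **Second risk:** loss of configurational purity by ring–chain tautomerism if the free lactol stays long in contact with catalyst, moisture or protic impurities.
- **Fallback:** it changes the protecting group at the slow position and sets out from 21. BCl3 with pentamethylbenzene (CH2Cl2, −78 °C) strips both benzyl groups to give the bromo triol F2. BnBr/K2CO3 in acetone re-benzylates only the two phenols to give the primary alcohol F3, and TBSCl/imidazole gives the silyl ether F4. The conditions of step 15 convert F4 into the silyl-protected (S)-benzyl acetal F5. Pyridine-buffered HF·pyridine (THF, 0 °C) frees the alcohol while the acetal is still locked, giving the hydroxymethyl (S)-benzyl acetal F6. A short hydrogenolysis then has to cleave only two aryl benzyl ethers and the acetal benzyl group. The fallback rejoins the route at 26.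

**Step 11.**
- **Main risk:** sluggish attack, because the phenoxide of 9 is stabilised by its ortho formyl group and flanked on both sides, so heating may be needed. At higher temperatures decomposition of the two aldehydes and attack of fluoride or carbonate on the activated arene become competitive.
- **Fallback:** it reverses the polarity of the ether synthesis. From 5, deprotonation of the C–H between the two bromides (LDA, THF, −78 °C) and DMF give the symmetric dibromo aldehyde F7. From 17, aqueous KOH in DMSO at rt replaces fluoride by oxygen to give the ring-A phenol F8. A copper-catalysed Ullmann-type coupling (CuI, N,N-dimethylglycine, Cs2CO3, dioxane, 90 °C, F7 in excess) joins F8 to either of the equivalent, formyl-activated bromides of F7. The fallback rejoins the route at 18 and also bypasses steps 4 and 5.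

**Step 5.**
- **Main risk:** incomplete or slow formylation, because the only free carbon lies between the phenoxide oxygen and a bromine atom. Magnesium-assisted loss of the neighbouring MOM group may occur on prolonged reflux.
- **Fallback:** it formylates before the second bromine is present. From 4, one equivalent of NBS gives the monobromide F9. Bromine–lithium exchange, borylation and oxidation as in step 4 give the bromine-free phenol F10, and the same magnesium-mediated formylation at an unhindered ortho carbon gives the salicylaldehyde F11. NBS then brominates the single remaining ring position, which is ortho and para to the two MOM ethers. The fallback rejoins the route at 9.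

**Step 9.**
- **Main risk:** slow oxidative addition and slow hydrolysis of the acyl-palladium at a bromide flanked by fluorine and methyl, with hydrodebromination and displacement of the activated fluoride by water as competing processes.
- **Fallback:** it replaces catalysis by organolithium chemistry on a masked aldehyde. From 14, ethylene glycol with catalytic TsOH (toluene, water removal) gives the dioxolane F12. Bromine–lithium exchange (n-BuLi, THF, −78 °C) and Boc2O give the tert-butyl ester dioxolane F13, and PPTS in aqueous acetone releases the aldehyde without touching the ester. The fallback rejoins the route at 17.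

## Further compounds

F1 | step 15 | (1R)-enantiomer of 25 | Cc1cc(OCc4ccccc4)c(C=O)c2c1C(=O)Oc1c(COCc4ccccc4)c(OCc4ccccc4)c3c(c1O2)[C@H](OCc1ccccc1)OC3=O
F2 | step 16 | 7-bromo-3,8-dihydroxy-9-(hydroxymethyl)-1-methyl-11-oxo-11H-dibenzo[b,e][1,4]dioxepine-4,6-dicarbaldehyde | Cc1cc(O)c(C=O)c2c1C(=O)Oc1c(CO)c(O)c(Br)c(C=O)c1O2
F3 | step 16 | 3,8-bis(benzyloxy)-7-bromo-9-(hydroxymethyl)-1-methyl-11-oxo-11H-dibenzo[b,e][1,4]dioxepine-4,6-dicarbaldehyde | Cc1cc(OCc4ccccc4)c(C=O)c2c1C(=O)Oc1c(CO)c(OCc4ccccc4)c(Br)c(C=O)c1O2
F4 | step 16 | 3,8-bis(benzyloxy)-7-bromo-9-{[(tert-butyldimethylsilyl)oxy]methyl}-1-methyl-11-oxo-11H-dibenzo[b,e][1,4]dioxepine-4,6-dicarbaldehyde | Cc1cc(OCc4ccccc4)c(C=O)c2c1C(=O)Oc1c(CO[Si](C)(C)C(C)(C)C)c(OCc4ccccc4)c(Br)c(C=O)c1O2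
F5 | step 16 | (S)-benzyl acetal analogue of 25 with CH2OTBS at C-9 | Cc1cc(OCc4ccccc4)c(C=O)c2c1C(=O)Oc1c(CO[Si](C)(C)C(C)(C)C)c(OCc4ccccc4)c3c(c1O2)[C@@H](OCc1ccccc1)OC3=O
F6 | step 16 | (S)-benzyl acetal analogue of 25 with free CH2OH at C-9 | Cc1cc(OCc4ccccc4)c(C=O)c2c1C(=O)Oc1c(CO)c(OCc4ccccc4)c3c(c1O2)[C@@H](OCc1ccccc1)OC3=O
F7 | step 11 | 4-[(benzyloxy)methyl]-2,6-dibromo-3,5-bis(methoxymethoxy)benzaldehyde | O=Cc1c(Br)c(OCOC)c(COCc2ccccc2)c(OCOC)c1Br
F8 | step 11 | tert-butyl 4-(benzyloxy)-3-formyl-2-hydroxy-6-methylbenzoate | Cc1cc(OCc2ccccc2)c(C=O)c(O)c1C(=O)OC(C)(C)C
F9 | step 5 | 3-[(benzyloxy)methyl]-1-bromo-2,4-bis(methoxymethoxy)benzene | COCOc1ccc(Br)c(OCOC)c1COCc1ccccc1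
F10 | step 5 | 3-[(benzyloxy)methyl]-2,4-bis(methoxymethoxy)phenol | Oc1ccc(OCOC)c(COCc2ccccc2)c1OCOC
F11 | step 5 | 4-[(benzyloxy)methyl]-2-hydroxy-3,5-bis(methoxymethoxy)benzaldehyde | O=Cc1cc(OCOC)c(COCc2ccccc2)c(OCOC)c1O
F12 | step 9 | 2-[6-(benzyloxy)-3-bromo-2-fluoro-4-methylphenyl]-1,3-dioxolane | Cc1cc(OCc2ccccc2)c(C2OCCO2)c(F)c1Br
F13 | step 9 | tert-butyl 4-(benzyloxy)-3-(1,3-dioxolan-2-yl)-2-fluoro-6-methylbenzoate | Cc1cc(OCc2ccccc2)c(C2OCCO2)c(F)c1C(=O)OC(C)(C)C
A1 | alternative 1 | (1S)-6-(benzyloxy)-1-[(1R)-1-phenylethoxy]hexa-2,4-diyn-1-yl 3-[benzyl(dimethyl)silyl]prop-2-ynoate | C(OCc1ccccc1)C#CC#C[C@@H](O[C@H](C)c1ccccc1)OC(=O)C#C[Si](C)(C)Cc1ccccc1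
A2 | alternative 1 | 4-(benzyloxy)-3-formyl-2-hydroxy-6-methylbenzoic acid | Cc1cc(OCc2ccccc2)c(C=O)c(O)c1C(=O)O
A3 | alternative 1 | silyl depside with complete phthalide acetal | Cc1cc(OCc4ccccc4)c(C=O)c(O)c1C(=O)Oc1c(COCc4ccccc4)c([Si](C)(C)Cc4ccccc4)c3c(c1)[C@@H](O[C@H](C)c1ccccc1)OC3=O
A4 | alternative 2 | 1-aryloxy-3-[(benzyloxy)methyl]-4-methoxy-2,4-bis(trimethylsilyloxy)buta-1,3-diene carrying ring A as allyl ester and dioxolane | C=CCOC(=O)c1c(C)cc(OCc2ccccc2)c(C2OCCO2)c1OC=C(O[Si](C)(C)C)C(COCc1ccccc1)=C(OC)O[Si](C)(C)C
A5 | alternative 2 | (5S)-3-bromo-5-[(1R)-1-phenylethoxy]furan-2(5H)-one | BrC1=C[C@@H](O[C@H](C)c2ccccc2)OC1=O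
A6 | alternative 2 | diaryl ether with complete ring B and lactol acetal | C=CCOC(=O)c1c(C)cc(OCc2ccccc2)c(C2OCCO2)c1Oc1c(O)c(COCc2ccccc2)c(O)c3c1[C@@H](O[C@H](C)c1ccccc1)OC3=O
A7 | alternative 3 | ring-B phthalide acetal bearing a but-2-ynoate at O-10 and a 3-(silyloxy)prop-1-ynyl ether at O-5 | CC#CC(=O)Oc1c(COCc4ccccc4)c(OCc4ccccc4)c3c(c1OC#CCO[Si](C)(C)C(C)(C)C)[C@@H](O[C@H](C)c1ccccc1)OC3=O
A8 | alternative 3 | benzyl ethynyl ether | C#COCc1ccccc1
A9 | alternative 3 | depsidone with ring-A silyloxymethyl group | Cc1cc(OCc4ccccc4)c(CO[Si](C)(C)C(C)(C)C)c2c1C(=O)Oc1c(COCc4ccccc4)c(OCc4ccccc4)c3c(c1O2)[C@@H](O[C@H](C)c1ccccc1)OC3=O
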